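**Retrosynthetic overview**
1. Target 32 ⇐ C16–C17: epoxy triflate 29 + homoallylic Grignard reagent 31 (CuBr·SMe2-catalysed SN2 at the primary triflate).
2. 29 ⇐ 28 ⇐ 27: hydroxyl-directed Ti(OiPr)4/diethyl tartrate epoxidation (C–O bonds; sets C14 and C15; oxidises one C=C of five). The oxirane is the only ring and is formed in step 12.
3. 27 ⇐ C8–C9: Grignard reagent 26 + monochloride 7 of the C2-symmetric C10 diol 6 (double Wittig on succinaldehyde).
4. Iodide 18 ⇐ C4–C5: dianion 16 of (S)-alcohol 14 + iodide 15 (from (R)-alcohol 11); iodide 23 ⇐ alcohol 22.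
5. 11, 14 and 22 ⇐ isoprene (8) or myrcene (19) + CO2 by a new CuH-catalysed enantioselective hydroxymethylation (sets C3, C7 and C18).

Convention: C1–C24 is the main chain of the target, counted from the isopropenyl CH2 (C1); the oxirane carbons are C14 and C15.
In the new hydroxymethylation the first run shows which ligand enantiomer delivers the drawn configuration in step 4 and which in steps 5 and 9.

**Route**

Step 1
Reactants: 1 2,5-dimethoxytetrahydrofuran; 2 ethyl 2-(triphenyl-λ5-phosphanylidene)propanoate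
Product: 5 diethyl (2E,6E)-2,7-dimethylocta-2,6-dienedioate, via butanedial 3 (not isolated), via mono-olefination aldehyde 4 (not isolated)
Conditions: 0.6 M aq. HCl, 70 °C, 1 h; NaHCO3 to pH 7; then 2 (2.3 equiv), CH2Cl2, rt, 16 h
Reagents that add atoms: none
Why: acid hydrolysis of the bis-acetal frees succinaldehyde, and a double Wittig olefination with the stabilised α-methyl ylide gives both trisubstituted enoates with the usual ≥95:5 E selectivity, so the C2-symmetric C9–C16 core arises in one pot with no stereocentre to set.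

Step 2
Reactants: 5 diethyl (2E,6E)-2,7-dimethylocta-2,6-dienedioate
Product: 6 (2E,6E)-2,7-dimethylocta-2,6-diene-1,8-diol
Conditions: i-Bu2AlH (4.4 equiv), CH2Cl2, −78 → 0 °C; aq. potassium sodium tartrate
Reagents that add atoms: none
Why: i-Bu2AlH reduces α,β-unsaturated esters by clean 1,2-addition (ester to allylic alcohol reduction) without touching the alkene geometry.

Step 3
Reactants: 6 (2E,6E)-2,7-dimethylocta-2,6-diene-1,8-diol
Product: 7 (2E,6E)-8-chloro-2,7-dimethylocta-2,6-dien-1-ol
Conditions: N-chlorosuccinimide (0.55 equiv), Me2S (0.65 equiv), CH2Cl2, −30 → 0 °C; unreacted 6 recovered and recycled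
Reagents that add atoms: N-chlorosuccinimide, ClN1C(=O)CCC1=O
Why: the Corey–Kim chlorination converts a primary allylic alcohol into the chloride by SN2 at carbon without allylic transposition or E/Z change, and because 6 is C2-symmetric the statistical mono-reaction gives a single monochloride (about 45 % per pass) whose two ends are now different.

Step 4
Reactants: 8 isoprene
Product: 11 (2R)-2,3-dimethylbut-3-en-1-ol, via silyl ester 9 (not isolated), via silyl ether 10 (not isolated)
Conditions: Cu(OAc)2 (5 mol %), DTBM-SEGPHOS (5.5 mol %, enantiomer chosen for (R)-11), HSiMe(OMe)2 (4 equiv), CO2 (1 atm), cyclohexane, sealed tube, 40 °C, 24 h; then NH4F (cat.), MeOH, rt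
Reagents that add atoms: carbon dioxide, O=C=O
Why: Proposed new method: copper hydride-catalysed enantioselective 4,3-hydro-hydroxymethylation of a 2-alkyl-1,3-diene with CO2, in which L*Cu–H adds across the unsubstituted vinyl group (H to C4), the allylcopper settles as the primary σ-allyl isomer (Cu on the CH2 carbon) and inserts CO2 at the γ-carbon through a closed six-membered SE2′ transition state inside the chiral bisphosphine pocket, which sets the CH(CH3) stereocentre next to the 1,1-disubstituted alkene, after which the silane returns L*Cu–H and reduces silyl ester 9 to silyl ether 10 in the same pot; the closest known reaction types are the CuH-catalysed asymmetric reductive hydroxymethylation of styrenes and 1-aryl-1,3-dienes with CO2 and the CuH-catalysed enantioselective allylation of ketones with 1,3-dienes, neither shown for a simple 2-alkyl diene giving this α-methyl-β-methylene alcohol.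

Step 5
Reactants: 8 isoprene
Product: 14 (2S)-2,3-dimethylbut-3-en-1-ol, via silyl ester 12 (not isolated), via silyl ether 13 (not isolated)
Conditions: Cu(OAc)2 (5 mol %), DTBM-SEGPHOS (5.5 mol %, enantiomer chosen for (S)-14), HSiMe(OMe)2 (4 equiv), CO2 (1 atm), cyclohexane, sealed tube, 40 °C, 24 h; then NH4F (cat.), MeOH, rt
Reagents that add atoms: carbon dioxide, O=C=O
Why: Proposed new method: the same CuH-catalysed 4,3-hydro-hydroxymethylation as in step 4 (hydrocupration of the vinyl group, γ-selective CO2 insertion of the primary σ-allylcopper, in situ silane reduction; closest known type again the CuH/CO2 hydroxymethylation of styrenes and aryl dienes), run with the mirror-image ligand so that the opposite face of the allyl unit is carboxylated and the (S)-alcohol results.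

Step 6
Reactants: 11 (2R)-2,3-dimethylbut-3-en-1-ol
Product: 15 (3R)-4-iodo-2,3-dimethylbut-1-ene
Conditions: PPh3, I2, imidazole, CH2Cl2, 0 °C, dark
Reagents that add atoms: iodine, II
Why: Appel-type iodination replaces the primary hydroxyl by SN2 at CH2, so the neighbouring allylic stereocentre is not involved.

Step 7
Reactants: 14 (2S)-2,3-dimethylbut-3-en-1-ol; 15 (3R)-4-iodo-2,3-dimethylbut-1-ene
Product: 17 (2S,6S)-2,6,7-trimethyl-3-methylideneoct-7-en-1-ol, via dilithio dianion 16 (not isolated)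
Conditions: 14, n-BuLi (2.2 equiv), TMEDA (2.2 equiv), Et2O/hexane, 0 °C → rt, 8 h; then 15 (0.9 equiv), THF, −78 → 0 °C; H2O
Reagents that add atoms: none
Why: alkoxide-directed allylic lithiation of the vinylic methyl group (as known for 3-methylbut-3-en-1-ol) gives a 2-substituted allyl anion whose two termini are equivalent and which does not include the stereocentre, and its SN2 alkylation by the primary iodide at low temperature (which also holds back E2) forms C4–C5 with C3 (from 15) and C7 (from 14) carried over unchanged.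

Step 8
Reactants: 17 (2S,6S)-2,6,7-trimethyl-3-methylideneoct-7-en-1-ol
Product: 18 (3S,7S)-8-iodo-2,3,7-trimethyl-6-methylideneoct-1-ene
Conditions: PPh3, I2, imidazole, CH2Cl2, 0 °C, dark
Reagents that add atoms: iodine, II
Why: Appel-type iodination by SN2 at the primary carbon leaves both stereocentres untouched (the descriptor at C7 is S here only because CH2I outranks the vinylic carbon).

Step 9
Reactants: 19 myrcene (7-methyl-3-methylideneocta-1,6-diene)
Product: 22 (2S)-2,7-dimethyl-3-methylideneoct-6-en-1-ol, via silyl ester 20 (not isolated), via silyl ether 21 (not isolated)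
Conditions: Cu(OAc)2 (5 mol %), DTBM-SEGPHOS (5.5 mol %, enantiomer chosen for (S)-22), HSiMe(OMe)2 (4 equiv), CO2 (1 atm), cyclohexane, sealed tube, 40 °C, 24 h; then NH4F (cat.), MeOH, rt
Reagents that add atoms: carbon dioxide, O=C=O
Why: Proposed new method: the same copper hydride-catalysed hydro-hydroxymethylation as in steps 4 and 5, applied to the 2-alkyl diene myrcene, in which L*Cu–H adds only across the unsubstituted vinyl group (H to C1; the remote trisubstituted alkene is inert to copper hydride), the primary σ-allylcopper inserts CO2 at the γ-carbon through the six-membered SE2′ transition state and the silane reduces silyl ester 20 to silyl ether 21, so that with the ligand enantiomer of step 5 (the homoprenyl chain merely replaces the methyl group of isoprene) the (S)-centre that becomes C18 is set; the closest known reaction types are again the CuH-catalysed asymmetric hydroxymethylation of styrenes and 1-aryl-1,3-dienes with CO2 and the CuH-catalysed enantioselective allylation of ketones with 2-substituted 1,3-dienes.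

Step 10
Reactants: 22 (2S)-2,7-dimethyl-3-methylideneoct-6-en-1-ol
Product: 23 (7S)-8-iodo-2,7-dimethyl-6-methylideneoct-2-ene
Conditions: PPh3, I2, imidazole, CH2Cl2, 0 °C, dark
Reagents that add atoms: iodine, II
Why: Appel-type iodination by SN2 at the primary carbon, stereocentre untouched.

Step 11
Reactants: 7 (2E,6E)-8-chloro-2,7-dimethylocta-2,6-dien-1-ol; 18 (3S,7S)-8-iodo-2,3,7-trimethyl-6-methylideneoct-1-ene
Product: 27 (2E,6E,10R,14S)-2,7,10,14,15-pentamethyl-11-methylidenehexadeca-2,6,15-trien-1-ol, via lithium alkoxide 24 (not isolated), via alkyllithium 25 (not isolated), via alkylmagnesium bromide 26 (not isolated)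
Conditions: 18, t-BuLi (2.1 equiv), Et2O/pentane, −78 °C; MgBr2·OEt2 (1.05 equiv), −78 → −40 °C; added to 7 (1.3 equiv) pre-treated with n-BuLi (1.0 equiv per 7), THF, −78 °C; Li2CuCl4 (3 mol %), −40 → 0 °C; H2O
Reagents that add atoms: none
Why: iodine–lithium exchange at −78 °C and transmetalation give the primary Grignard reagent without homoallyl–cyclopropylcarbinyl scrambling, and under Li2CuCl4 catalysis (allyl–alkyl coupling of the Kochi/Schlosser type) it displaces the primary allylic chloride at the α-carbon with retention of the E geometry, the alkoxide being a spectator and no stereocentre being formed.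

Step 12
Reactants: 27 (2E,6E,10R,14S)-2,7,10,14,15-pentamethyl-11-methylidenehexadeca-2,6,15-trien-1-ol
Product: 28 [(2R,3R)-2-methyl-3-[(3E,7R,11S)-4,7,11,12-tetramethyl-8-methylidenetrideca-3,12-dien-1-yl]oxiran-2-yl]methanol
Conditions: Ti(OiPr)4 (10 mol %), D-(−)-diethyl tartrate (12 mol %), t-BuOOH (2 equiv, anhydrous in isooctane), 4 Å molecular sieves, CH2Cl2, −20 °C
Reagents that add atoms: tert-butyl hydroperoxide, CC(C)(C)OO
Why: Katsuki–Sharpless asymmetric epoxidation, the key C–O bond-forming step, in which only the allylic alcohol binds the Ti(OiPr)4–tartrate catalyst so that of the five C=C bonds only C14=C15 is oxidised, and with D-(−)-diethyl tartrate oxygen is delivered to the face that gives the (2R,3R)-epoxy alcohol (E-2-methyl-3-alkyl allylic alcohols give the 2S,3S series with the L-tartrate), setting C14 and C15 in about 95:5 selectivity.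

Step 13
Reactants: 28 [(2R,3R)-2-methyl-3-[(3E,7R,11S)-4,7,11,12-tetramethyl-8-methylidenetrideca-3,12-dien-1-yl]oxiran-2-yl]methanol; 23 (7S)-8-iodo-2,7-dimethyl-6-methylideneoct-2-ene
Product: 32 (2R,3R)-2-[(3R)-3,8-dimethyl-4-methylidenenon-7-en-1-yl]-2-methyl-3-[(3E,7R,11S)-4,7,11,12-tetramethyl-8-methylidenetrideca-3,12-dien-1-yl]oxirane (CNP0279512.1), via epoxy triflate 29 (not isolated), via alkyllithium 30 (not isolated), via alkylmagnesium bromide 31 (not isolated)
Conditions: 28, Tf2O (1.1 equiv), 2,6-lutidine (1.5 equiv), CH2Cl2, −78 °C, cold pentane filtration; 23 (1.5 equiv), t-BuLi (2.1 equiv per 23), Et2O/pentane, −78 °C; MgBr2·OEt2; CuBr·SMe2 (10 mol %), crude 29, Et2O/THF, −78 → −40 °C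
Reagents that add atoms: none
Why: a primary triflate is displaced by a Grignard reagent under CuBr·SMe2 catalysis at −78 °C (Kotsuki-type triflate coupling) much faster than the trisubstituted oxirane is opened at its hindered secondary carbon, so C16–C17 is formed by SN2 at CH2 with all five stereocentres untouched.

**Compound list**
1 | 2,5-dimethoxytetrahydrofuran (cis/trans mixture) | COC1CCC(OC)O1 | starting material
2 | ethyl 2-(triphenyl-λ5-phosphanylidene)propanoate | CCOC(=O)C(C)=P(c1ccccc1)(c1ccccc1)c1ccccc1 | starting material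
3 | butanedial (succinaldehyde) | O=CCCC=O | intermediate
4 | ethyl (2E)-2-methyl-6-oxohex-2-enoate | CCOC(=O)/C(C)=C/CCC=O | intermediate
5 | diethyl (2E,6E)-2,7-dimethylocta-2,6-dienedioate | CCOC(=O)/C(C)=C/CC/C=C(\C)C(=O)OCC | intermediate
6 | (2E,6E)-2,7-dimethylocta-2,6-diene-1,8-diol | OC/C(C)=C/CC/C=C(\C)CO | intermediate
7 | (2E,6E)-8-chloro-2,7-dimethylocta-2,6-dien-1-ol | OC/C(C)=C/CC/C=C(\C)CCl | intermediate
8 | isoprene (2-methylbuta-1,3-diene) | C=CC(C)=C | starting material
9 | dimethoxy(methyl)silyl (2R)-2,3-dimethylbut-3-enoate | C=C(C)[C@@H](C)C(=O)O[Si](C)(OC)OC | intermediate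
10 | {[(2R)-2,3-dimethylbut-3-en-1-yl]oxy}(dimethoxy)methylsilane | C=C(C)[C@@H](C)CO[Si](C)(OC)OC | intermediate
11 | (2R)-2,3-dimethylbut-3-en-1-ol | C=C(C)[C@@H](C)CO | intermediate
12 | dimethoxy(methyl)silyl (2S)-2,3-dimethylbut-3-enoate | C=C(C)[C@H](C)C(=O)O[Si](C)(OC)OC | intermediate
13 | {[(2S)-2,3-dimethylbut-3-en-1-yl]oxy}(dimethoxy)methylsilane | C=C(C)[C@H](C)CO[Si](C)(OC)OC | intermediate
14 | (2S)-2,3-dimethylbut-3-en-1-ol | C=C(C)[C@H](C)CO | intermediate
15 | (3R)-4-iodo-2,3-dimethylbut-1-ene | C=C(C)[C@@H](C)CI | intermediate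
16 | lithium (2S)-3-(lithiomethyl)-2-methylbut-3-en-1-olate (dianion of 14) | [Li]CC(=C)[C@H](C)CO[Li] | intermediate
17 | (2S,6S)-2,6,7-trimethyl-3-methylideneoct-7-en-1-ol | C=C(CC[C@H](C)C(=C)C)[C@H](C)CO | intermediate
18 | (3S,7S)-8-iodo-2,3,7-trimethyl-6-methylideneoct-1-ene | C=C(CC[C@H](C)C(=C)C)[C@H](C)CI | intermediate
19 | myrcene (7-methyl-3-methylideneocta-1,6-diene) | C=CC(=C)CCC=C(C)C | starting material
20 | dimethoxy(methyl)silyl (2S)-2,7-dimethyl-3-methylideneoct-6-enoate | CC(C)=CCCC(=C)[C@H](C)C(=O)O[Si](C)(OC)OC | intermediate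
21 | {[(2S)-2,7-dimethyl-3-methylideneoct-6-en-1-yl]oxy}(dimethoxy)methylsilane | CC(C)=CCCC(=C)[C@H](C)CO[Si](C)(OC)OC | intermediate
22 | (2S)-2,7-dimethyl-3-methylideneoct-6-en-1-ol | CC(C)=CCCC(=C)[C@H](C)CO | intermediate
23 | (7S)-8-iodo-2,7-dimethyl-6-methylideneoct-2-ene | CC(C)=CCCC(=C)[C@H](C)CI | intermediate
24 | lithium (2E,6E)-8-chloro-2,7-dimethylocta-2,6-dien-1-olate | [Li]OC/C(C)=C/CC/C=C(\C)CCl | intermediate
25 | [(2R,6S)-2,6,7-trimethyl-3-methylideneoct-7-en-1-yl]lithium (18 with I replaced by Li, same spatial arrangement) | C=C(CC[C@H](C)C(=C)C)[C@H](C)C[Li] | intermediate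
26 | bromo[(2S,6S)-2,6,7-trimethyl-3-methylideneoct-7-en-1-yl]magnesium | C=C(CC[C@H](C)C(=C)C)[C@H](C)C[Mg]Br | intermediate
27 | (2E,6E,10R,14S)-2,7,10,14,15-pentamethyl-11-methylidenehexadeca-2,6,15-trien-1-ol | C=C(CC[C@H](C)C(=C)C)[C@H](C)CC/C(C)=C/CC/C=C(\C)CO | intermediate
28 | [(2R,3R)-2-methyl-3-[(3E,7R,11S)-4,7,11,12-tetramethyl-8-methylidenetrideca-3,12-dien-1-yl]oxiran-2-yl]methanol | C=C(CC[C@H](C)C(=C)C)[C@H](C)CC/C(C)=C/CC[C@H]1O[C@]1(C)CO | intermediate
29 | [(2R,3R)-2-methyl-3-[(3E,7R,11S)-4,7,11,12-tetramethyl-8-methylidenetrideca-3,12-dien-1-yl]oxiran-2-yl]methyl trifluoromethanesulfonate | C=C(CC[C@H](C)C(=C)C)[C@H](C)CC/C(C)=C/CC[C@H]1O[C@]1(C)COS(=O)(=O)C(F)(F)F | intermediate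
30 | [(2R)-2,7-dimethyl-3-methylideneoct-6-en-1-yl]lithium (23 with I replaced by Li, same spatial arrangement) | CC(C)=CCCC(=C)[C@H](C)C[Li] | intermediate
31 | bromo[(2S)-2,7-dimethyl-3-methylideneoct-6-en-1-yl]magnesium | CC(C)=CCCC(=C)[C@H](C)C[Mg]Br | intermediate
32 | (2R,3R)-2-[(3R)-3,8-dimethyl-4-methylidenenon-7-en-1-yl]-2-methyl-3-[(3E,7R,11S)-4,7,11,12-tetramethyl-8-methylidenetrideca-3,12-dien-1-yl]oxirane; chain descriptors 3S,7R,10E,14R,15R,18R | C=C(CC[C@H](C)C(=C)C)[C@H](C)CC/C(C)=C/CC[C@H]1O[C@]1(C)CC[C@@H](C)C(=C)CCC=C(C)C | target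

**Step count**
Total: 13 steps. Longest linear sequence: 7 steps (4 → 6 → 7 → 8 → 11 → 12 → 13, from isoprene).

**The three steps most likely to fail**

1. Step 4 (the new hydroxymethylation; steps 5 and 9 are runs of the same reaction and share the risk). Possible failures are the linear 4,1-adduct, low enantioselectivity, or drift of the β,γ-unsaturated carboxylate into conjugation, which would erase the stereocentre. The fallback is the known Evans deconjugative α-methylation. It does not branch from a compound of the route: it replaces 8 and 19, sets out from commercial 3-methylbut-2-enoyl chloride, (2E)-3,7-dimethylocta-2,6-dienoic acid (geranic acid) and (4R)- or (4S)-4-benzyl-1,3-oxazolidin-2-one, and comes back to the route at 11, at 14 and at 22. The (4R)-auxiliary is N-acylated (n-BuLi, THF, −78 °C, then the acid chloride) to (4R)-4-benzyl-3-(3-methylbut-2-enoyl)-1,3-oxazolidin-2-one F1. NaN(SiMe3)2 (THF, −78 °C) removes a γ-proton to give the chelated sodium (Z)-dienolate F2, which MeI alkylates at the α-carbon on the face away from the benzyl group to give (4R)-4-benzyl-3-[(2R)-2,3-dimethylbut-3-enoyl]-1,3-oxazolidin-2-one F3. LiBH4 (Et2O, 1 equiv H2O, 0 °C) then releases 11 and the auxiliary. In the same way the (4S)-auxiliary gives (4S)-4-benzyl-3-(3-methylbut-2-enoyl)-1,3-oxazolidin-2-one F4, its sodium (Z)-dienolate F5 and (4S)-4-benzyl-3-[(2S)-2,3-dimethylbut-3-enoyl]-1,3-oxazolidin-2-one F6, which LiBH4 reduces to 14. For 22, the (4S)-auxiliary is N-acylated with geranic acid (PivCl, Et3N, LiCl, THF) to (4S)-4-benzyl-3-[(2E)-3,7-dimethylocta-2,6-dienoyl]-1,3-oxazolidin-2-one F7. NaN(SiMe3)2 removes a proton from the C3 methyl group, which lies cis to the carbonyl group in the 2E isomer, to give the sodium (Z)-dienolate F8. MeI then gives (4S)-4-benzyl-3-[(2S)-2,7-dimethyl-3-methylideneoct-6-enoyl]-1,3-oxazolidin-2-one F9, which LiBH4 reduces to 22.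

2. Step 13 (triflate displacement next to the fully substituted oxirane carbon). C16 is neopentyl-like, so the Grignard reagent or the halide salts may open the oxirane, or the triflate may decompose. The fallback sets out from 27 and comes back at 32; it forms C16–C17 by opening a terminal epoxide and then re-closes the oxirane by a C–O bond. Sharpless epoxidation of 27 with L-(+)-diethyl tartrate gives the diastereomeric epoxy alcohol [(2S,3S)-2-methyl-3-[(3E,7R,11S)-4,7,11,12-tetramethyl-8-methylidenetrideca-3,12-dien-1-yl]oxiran-2-yl]methanol F10. Its lithium alkoxide (n-BuLi, LiCl, THF, 0 °C → rt) equilibrates by Payne rearrangement, with inversion at C15, to the terminal epoxide lithium (1S,4E,8R,12S)-5,8,12,13-tetramethyl-9-methylidene-1-[(2R)-2-methyloxiran-2-yl]tetradeca-4,13-dien-1-olate F11. Grignard reagent 31 with catalytic CuI opens F11 at its unhindered CH2 to give (3S,7R,10E,14S,15R,18R)-2,3,7,10,15,18,23-heptamethyl-6,19-dimethylidenetetracosa-1,10,22-triene-14,15-diol F12. MsCl/pyridine at 0 °C mesylates only the secondary hydroxyl to give (3S,7R,10E,14S,15R,18R)-15-hydroxy-2,3,7,10,15,18,23-heptamethyl-6,19-dimethylidenetetracosa-1,10,22-trien-14-yl methanesulfonate F13. K2CO3 in MeOH closes the oxirane with inversion at C14, so that both oxirane carbons are inverted relative to F10 and 32 results.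

3. Step 11 (Li2CuCl4-catalysed allyl–alkyl coupling). γ-Attack (SN2′) would give a branched isomer that is hard to separate, and the unprotected alkoxide may slow the catalyst. The fallback sets out from 18 (and uses 24) and comes back at 27. PhSO2Na in DMF converts 18 into {[(2S,6S)-2,6,7-trimethyl-3-methylideneoct-7-en-1-yl]sulfonyl}benzene F14. n-BuLi (THF/DMPU, −78 °C) gives the α-sulfonyl carbanion [(2S,6S)-2,6,7-trimethyl-3-methylidene-1-(phenylsulfonyl)oct-7-en-1-yl]lithium F15, which alkylates the primary allylic chloride of 24 cleanly at the α-carbon to give (2E,6E,10S,14S)-2,7,10,14,15-pentamethyl-11-methylidene-9-(phenylsulfonyl)hexadeca-2,6,15-trien-1-ol F16 (both C9 epimers). Sodium amalgam (Na/Hg) with Na2HPO4 in MeOH/THF at −20 °C removes the non-allylic sulfonyl group to give 27.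

**Further compounds**
F1 | step 4 | (4R)-4-benzyl-3-(3-methylbut-2-enoyl)-1,3-oxazolidin-2-one | CC(C)=CC(=O)N1[C@H](Cc2ccccc2)COC1=O
F2 | step 4 | sodium (1Z)-1-[(4R)-4-benzyl-2-oxo-1,3-oxazolidin-3-yl]-3-methylbuta-1,3-dien-1-olate | C=C(C)/C=C(\[O-])N1[C@H](Cc2ccccc2)COC1=O.[Na+]
F3 | step 4 | (4R)-4-benzyl-3-[(2R)-2,3-dimethylbut-3-enoyl]-1,3-oxazolidin-2-one | C=C(C)[C@@H](C)C(=O)N1[C@H](Cc2ccccc2)COC1=O
F4 | step 5 | (4S)-4-benzyl-3-(3-methylbut-2-enoyl)-1,3-oxazolidin-2-one | CC(C)=CC(=O)N1[C@@H](Cc2ccccc2)COC1=O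
F5 | step 5 | sodium (1Z)-1-[(4S)-4-benzyl-2-oxo-1,3-oxazolidin-3-yl]-3-methylbuta-1,3-dien-1-olate | C=C(C)/C=C(\[O-])N1[C@@H](Cc2ccccc2)COC1=O.[Na+]
F6 | step 5 | (4S)-4-benzyl-3-[(2S)-2,3-dimethylbut-3-enoyl]-1,3-oxazolidin-2-one | C=C(C)[C@H](C)C(=O)N1[C@@H](Cc2ccccc2)COC1=O
F7 | step 9 | (4S)-4-benzyl-3-[(2E)-3,7-dimethylocta-2,6-dienoyl]-1,3-oxazolidin-2-one | CC(C)=CCC/C(C)=C/C(=O)N1[C@@H](Cc2ccccc2)COC1=O
F8 | step 9 | sodium (1Z)-1-[(4S)-4-benzyl-2-oxo-1,3-oxazolidin-3-yl]-7-methyl-3-methylideneocta-1,6-dien-1-olate | CC(C)=CCCC(=C)/C=C(\[O-])N1[C@@H](Cc2ccccc2)COC1=O.[Na+]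
F9 | step 9 | (4S)-4-benzyl-3-[(2S)-2,7-dimethyl-3-methylideneoct-6-enoyl]-1,3-oxazolidin-2-one | CC(C)=CCCC(=C)[C@H](C)C(=O)N1[C@@H](Cc2ccccc2)COC1=O
F10 | step 13 | [(2S,3S)-2-methyl-3-[(3E,7R,11S)-4,7,11,12-tetramethyl-8-methylidenetrideca-3,12-dien-1-yl]oxiran-2-yl]methanol | C=C(CC[C@H](C)C(=C)C)[C@H](C)CC/C(C)=C/CC[C@@H]1O[C@@]1(C)CO
F11 | step 13 | lithium (1S,4E,8R,12S)-5,8,12,13-tetramethyl-9-methylidene-1-[(2R)-2-methyloxiran-2-yl]tetradeca-4,13-dien-1-olate | C=C(CC[C@H](C)C(=C)C)[C@H](C)CC/C(C)=C/CC[C@H](O[Li])[C@@]1(C)CO1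
F12 | step 13 | (3S,7R,10E,14S,15R,18R)-2,3,7,10,15,18,23-heptamethyl-6,19-dimethylidenetetracosa-1,10,22-triene-14,15-diol | C=C(CC[C@H](C)C(=C)C)[C@H](C)CC/C(C)=C/CC[C@H](O)[C@](C)(O)CC[C@@H](C)C(=C)CCC=C(C)C
F13 | step 13 | (3S,7R,10E,14S,15R,18R)-15-hydroxy-2,3,7,10,15,18,23-heptamethyl-6,19-dimethylidenetetracosa-1,10,22-trien-14-yl methanesulfonate | C=C(CC[C@H](C)C(=C)C)[C@H](C)CC/C(C)=C/CC[C@H](OS(C)(=O)=O)[C@](C)(O)CC[C@@H](C)C(=C)CCC=C(C)C
F14 | step 11 | {[(2S,6S)-2,6,7-trimethyl-3-methylideneoct-7-en-1-yl]sulfonyl}benzene | C=C(CC[C@H](C)C(=C)C)[C@H](C)CS(=O)(=O)c1ccccc1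
F15 | step 11 | [(2S,6S)-2,6,7-trimethyl-3-methylidene-1-(phenylsulfonyl)oct-7-en-1-yl]lithium | C=C(CC[C@H](C)C(=C)C)[C@H](C)C([Li])S(=O)(=O)c1ccccc1
F16 | step 11 | (2E,6E,10S,14S)-2,7,10,14,15-pentamethyl-11-methylidene-9-(phenylsulfonyl)hexadeca-2,6,15-trien-1-ol (C9 epimers) | C=C(CC[C@H](C)C(=C)C)[C@H](C)C(C/C(C)=C/CC/C=C(\C)CO)S(=O)(=O)c1ccccc1
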